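The route rests on disconnecting the bond between the methyl-bearing olefinic carbon of the furan-side trisubstituted alkene and the allylic CH2 next to it. The key step joins three components in one operation: a homoallylic alkylcopper that carries the (S)-methyl stereocentre and a silylalkyne, 5-lithio-2,3-dihydrofuran and MeI. A 1,2-metalate rearrangement of the mixed cuprate forms this bond with ring opening, and methylation then fixes the E geometry. The step exploits the C(CH3)=CH–CH2–CH2 unit that leads to furan C3, which maps onto C5, C4, C3 and C2 of 2,3-dihydrofuran; the expelled ring oxygen becomes the handle for the 3-furyl ring. The (Z)-ylidenebutenolide ring is closed last from the alkyne.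

Key step: step 8

Remark: the stereocentre is (S) and is bought with (S)-citronellal; the enol-lactone alkene is Z (side chain cis to the ring oxygen); cuprates 9, 10, 14 and 15 are drawn as the simplest monomeric formulations.

Remark: 5-lithio-2,3-dihydrofuran 7 is made once, on a scale that covers both homologations, and is assumed to hold its titre as a THF/pentane solution at −30 °C under argon between steps 6 and 8; it is titrated again before step 8.

Step 1
Reactants: 1 (S)-citronellal
Product: 2 (S)-3,7-dimethyloct-6-en-1-yne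
Conditions: C4F9SO2F (NfF), P2-Et phosphazene base, DMF, −20 °C → rt
Reagents that add atoms: none
Why: One-pot aldehyde-to-alkyne dehydration by enol nonaflate formation and base-induced E2 loss of nonaflate; the stereocentre is β to the carbonyl, is not enolised, and the phosphazene should be too weak to deprotonate the propargylic position of 2.

Step 2
Reactants: 2 (S)-3,7-dimethyloct-6-en-1-yne
Product: 3 (S)-(3,7-dimethyloct-6-en-1-yn-1-yl)triisopropylsilane
Conditions: n-BuLi, THF, −78 °C; then iPr3SiOTf, −78 → 0 °C
Reagents that add atoms: triisopropylsilyl trifluoromethanesulfonate, CC(C)[Si](OS(=O)(=O)C(F)(F)F)(C(C)C)C(C)C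
Why: C-silylation of the lithium acetylide gives a TIPS-alkyne that should survive the later organolithium, hydride, copper and zinc steps.

Step 3
Reactants: 3 (S)-(3,7-dimethyloct-6-en-1-yn-1-yl)triisopropylsilane
Product: 4 (S)-4-methyl-6-(triisopropylsilyl)hex-5-yn-1-ol
Conditions: O3, CH2Cl2/MeOH, −78 °C (Sudan Red 7B end point); then NaBH4 (excess), −78 → 0 °C
Reagents that add atoms: ozone, O=[O+][O-]
Why: Ozonolysis with reductive work-up, in which the electron-rich trisubstituted alkene should be cleaved far faster than the hindered silylalkyne.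

Step 4
Reactants: 4 (S)-4-methyl-6-(triisopropylsilyl)hex-5-yn-1-ol
Product: 5 (S)-(6-iodo-3-methylhex-1-yn-1-yl)triisopropylsilane
Conditions: I2, PPh3, imidazole, CH2Cl2, 0 °C → rt
Reagents that add atoms: iodine, II
Why: Appel-type iodination of the primary alcohol by SN2 displacement of the alkoxyphosphonium ion; the stereocentre is remote.

Step 5
Reactants: 6 2,3-dihydrofuran
Product: 7 5-lithio-2,3-dihydrofuran (titrated stock solution in THF/pentane)
Conditions: 6 (1.1 equiv), t-BuLi (1.0 equiv), THF/pentane, −78 → 0 °C, 30 min; kept at −30 °C under Ar; one portion for step 6 and one for step 8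
Reagents that add atoms: tert-butyllithium, [Li]C(C)(C)C
Why: Kinetic α-lithiation of the cyclic enol ether at the vinylic C5–H next to the ring oxygen, a standard metalation whose product solution should keep at −30 °C for the short time between its two uses.

Step 6
Reactants: 5 (S)-(6-iodo-3-methylhex-1-yn-1-yl)triisopropylsilane, 7 5-lithio-2,3-dihydrofuran
Product: 11 (S,E)-4,8-dimethyl-10-(triisopropylsilyl)dec-3-en-9-yn-1-ol, via alkyllithium 8 (not isolated), via lithium cuprate 9 (not isolated), via alkenylcopper alkoxide 10 (not isolated)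
Conditions: 5, t-BuLi (2 equiv), Et2O/pentane, −78 °C; CuBr·SMe2 (1 equiv), Me2S/Et2O, −78 °C; 7 (1 equiv, solution from step 5); −78 → 20 °C; MeI, HMPA, 0 → 20 °C; H2O quench
Reagents that add atoms: iodomethane, CI
Why: 1,2-Metalate rearrangement of the mixed cuprate 9, in which the alkyl group migrates from copper to the α-alkoxy alkenyl carbon with inversion and ring opening, followed by retentive C-methylation of alkenylcopper 10, should give the E alkene; alkyllithium 8 is a 5-hexynyllithium that could close a five-membered ring onto the silylalkyne, so it is kept at −78 °C and transmetalated at once.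

Step 7
Reactants: 11 (S,E)-4,8-dimethyl-10-(triisopropylsilyl)dec-3-en-9-yn-1-ol
Product: 12 (S,E)-(10-iodo-3,7-dimethyldec-7-en-1-yn-1-yl)triisopropylsilane
Conditions: I2, PPh3, imidazole, CH2Cl2, 0 °C → rt
Reagents that add atoms: iodine, II
Why: Appel-type iodination of the primary homoallylic alcohol; neutral conditions leave the alkene geometry and the silylalkyne untouched.

Step 8
Reactants: 12 (S,E)-(10-iodo-3,7-dimethyldec-7-en-1-yn-1-yl)triisopropylsilane, 7 5-lithio-2,3-dihydrofuran
Product: 16 (S,3E,7E)-4,8,12-trimethyl-14-(triisopropylsilyl)tetradeca-3,7-dien-13-yn-1-ol, via alkyllithium 13 (not isolated), via lithium cuprate 14 (not isolated), via alkenylcopper alkoxide 15 (not isolated)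
Conditions: 12, t-BuLi (2 equiv), Et2O/pentane, −78 °C; CuBr·SMe2 (1 equiv), Me2S/Et2O, −78 °C; 7 (1 equiv, re-titrated solution from step 5); −78 → 20 °C; MeI, HMPA, 0 → 20 °C; H2O quench
Reagents that add atoms: iodomethane, CI
Why: Iodine–lithium exchange on 12 gives the homoallylic alkyllithium 13, which is transmetalated to copper and combined with 7 to the ate complex 14; on warming, the alkyl group migrates from copper to the adjacent α-alkoxy sp2 carbon anti to the C–O bond (inversion at the carbenoid carbon) while the ring oxygen leaves as alkoxide, and the resulting alkenylcopper 15 is methylated by MeI with retention. The closest known reaction type is the 1,2-metalate rearrangement of cuprates made from α-lithiated cyclic enol ethers, established for the iterative assembly of homoallylic isoprenoid alcohols from homoallylic iodides. No ring is closed: the dihydrofuran ring is opened, and two nucleophilic carbons (the alkyl carbanion and the lithiated enol ether carbon) are united through the carbenoid character of C5 of the heterocycle. No stereocentre is formed; the only new stereo-element is the alkene geometry, which should be E because the ring holds oxygen cis to the CH2CH2 chain, migration is invertive (alkyl trans to that chain) and methylation is retentive (CH3 cis to it). The step needs clean transfer of the valuable alkyl ligand ahead of side reactions of 13 (attack on the silylalkyne, proton abstraction), which low-temperature exchange, immediate transmetalation and the remote, hindered TIPS-alkyne should secure; the (S)-stereocentre is not involved.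

Step 9
Reactants: 16 (S,3E,7E)-4,8,12-trimethyl-14-(triisopropylsilyl)tetradeca-3,7-dien-13-yn-1-ol
Product: 17 (S,7E,11E)-(14-iodo-3,7,11-trimethyltetradeca-7,11-dien-1-yn-1-yl)triisopropylsilane
Conditions: I2, PPh3, imidazole, CH2Cl2, 0 °C → rt
Reagents that add atoms: iodine, II
Why: Appel-type iodination of the primary alcohol under neutral conditions that leave both trisubstituted alkenes in place.

Step 10
Reactants: 17 (S,7E,11E)-(14-iodo-3,7,11-trimethyltetradeca-7,11-dien-1-yn-1-yl)triisopropylsilane, 18 3-bromofuran
Product: 20 (S,7E,11E)-[14-(furan-3-yl)-3,7,11-trimethyltetradeca-7,11-dien-1-yn-1-yl]triisopropylsilane, via alkylzinc iodide 19 (not isolated)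
Conditions: Zn dust, LiCl, THF, 25–40 °C; then 18, Pd(OAc)2 (2 mol%), SPhos (4 mol%), THF, 25 °C
Reagents that add atoms: none
Why: Zinc insertion into the primary iodide followed by Negishi coupling of alkylzinc iodide 19 with 3-bromofuran, with a biarylphosphine that favours reductive elimination over β-hydride elimination; the TIPS-alkyne and the alkenes should be inert.

Step 11
Reactants: 20 (S,7E,11E)-[14-(furan-3-yl)-3,7,11-trimethyltetradeca-7,11-dien-1-yn-1-yl]triisopropylsilane
Product: 21 3-[(S,3E,7E)-4,8,12-trimethyltetradeca-3,7-dien-13-yn-1-yl]furan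
Conditions: Bu4NF, THF, 0 °C → rt
Reagents that add atoms: none
Why: Fluoride-induced protodesilylation of the alkynylsilane; nothing else in 20 is sensitive to fluoride.

Step 12
Reactants: 22 methyl propiolate
Product: 23 methyl (Z)-2-(hydroxymethyl)-3-iodoacrylate
Conditions: MgI2 (1.2 equiv), monomeric CH2O (from cracked paraformaldehyde), CH2Cl2, −20 → 0 °C; H2O quench
Reagents that add atoms: formaldehyde, C=O; magnesium diiodide (MgI2), [Mg+2].[I-].[I-]
Why: β-Iodo Morita–Baylis–Hillman-type three-component reaction: conjugate addition of iodide gives the magnesium β-iodoallenolate, which should be hydroxymethylated at the α-carbon anti to iodine, so that iodine ends cis to the ester (Z, kinetic control at low temperature).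

Step 13
Reactants: 23 methyl (Z)-2-(hydroxymethyl)-3-iodoacrylate
Product: 24 (Z)-2-(hydroxymethyl)-3-iodoacrylic acid
Conditions: LiOH, THF/H2O, 0 °C; then 1 M HCl to pH 2
Reagents that add atoms: lithium hydroxide (LiOH), [Li+].[OH-]
Why: Mild saponification of the methyl ester; the vinylic iodide and the alkene geometry should survive hydroxide at 0 °C.

Step 14
Reactants: 21 3-[(S,3E,7E)-4,8,12-trimethyltetradeca-3,7-dien-13-yn-1-yl]furan, 24 (Z)-2-(hydroxymethyl)-3-iodoacrylic acid
Product: 26 (5Z)-5-[(2S,6E,10E)-13-(furan-3-yl)-2,6,10-trimethyltrideca-6,10-dien-1-ylidene]-3-(hydroxymethyl)furan-2(5H)-one, via enynoic acid 25 (not isolated)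
Conditions: Pd(PPh3)4 (5 mol%), CuI (5 mol%), Et3N (3 equiv), MeCN, 25 °C
Reagents that add atoms: none
Why: Tandem Sonogashira coupling and 5-exo-dig lactonisation: the carboxylate of 25 adds anti across the metal-activated alkyne, which should place the side chain cis to the ring oxygen (Z); the CH2OH group is trans to the alkyne and cannot cyclise, and the stereocentre is not involved.

Compound list
1 | (S)-citronellal, (S)-3,7-dimethyloct-6-enal | CC(C)=CCC[C@H](C)CC=O | starting material
2 | (S)-3,7-dimethyloct-6-en-1-yne | CC(C)=CCC[C@H](C)C#C | intermediate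
3 | (S)-(3,7-dimethyloct-6-en-1-yn-1-yl)triisopropylsilane | CC(C)=CCC[C@H](C)C#C[Si](C(C)C)(C(C)C)C(C)C | intermediate
4 | (S)-4-methyl-6-(triisopropylsilyl)hex-5-yn-1-ol | OCCC[C@H](C)C#C[Si](C(C)C)(C(C)C)C(C)C | intermediate
5 | (S)-(6-iodo-3-methylhex-1-yn-1-yl)triisopropylsilane | ICCC[C@H](C)C#C[Si](C(C)C)(C(C)C)C(C)C | intermediate
6 | 2,3-dihydrofuran | C1CC=CO1 | starting material
7 | 5-lithio-2,3-dihydrofuran (titrated stock solution) | [Li]C1=CCCO1 | intermediate
8 | (S)-[4-methyl-6-(triisopropylsilyl)hex-5-yn-1-yl]lithium | [Li]CCC[C@H](C)C#C[Si](C(C)C)(C(C)C)C(C)C | intermediate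
9 | lithium (4,5-dihydrofuran-2-yl)[(S)-4-methyl-6-(triisopropylsilyl)hex-5-yn-1-yl]cuprate | [Li+].O1CCC=C1[Cu-]CCC[C@H](C)C#C[Si](C(C)C)(C(C)C)C(C)C | intermediate
10 | lithium (S,Z)-4-cuprio-8-methyl-10-(triisopropylsilyl)dec-3-en-9-yn-1-olate (Cu cis to the CH2CH2O chain) | [Li]OCC/C=C(\[Cu])CCC[C@H](C)C#C[Si](C(C)C)(C(C)C)C(C)C | intermediate
11 | (S,E)-4,8-dimethyl-10-(triisopropylsilyl)dec-3-en-9-yn-1-ol | OCC/C=C(\C)CCC[C@H](C)C#C[Si](C(C)C)(C(C)C)C(C)C | intermediate
12 | (S,E)-(10-iodo-3,7-dimethyldec-7-en-1-yn-1-yl)triisopropylsilane | ICC/C=C(\C)CCC[C@H](C)C#C[Si](C(C)C)(C(C)C)C(C)C | intermediate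
13 | [(S,E)-4,8-dimethyl-10-(triisopropylsilyl)dec-3-en-9-yn-1-yl]lithium | [Li]CC/C=C(\C)CCC[C@H](C)C#C[Si](C(C)C)(C(C)C)C(C)C | intermediate
14 | lithium (4,5-dihydrofuran-2-yl)[(S,E)-4,8-dimethyl-10-(triisopropylsilyl)dec-3-en-9-yn-1-yl]cuprate | [Li+].O1CCC=C1[Cu-]CC/C=C(\C)CCC[C@H](C)C#C[Si](C(C)C)(C(C)C)C(C)C | intermediate
15 | lithium (S,3Z,7E)-4-cuprio-8,12-dimethyl-14-(triisopropylsilyl)tetradeca-3,7-dien-13-yn-1-olate (Cu cis to the CH2CH2O chain) | [Li]OCC/C=C(\[Cu])CC/C=C(\C)CCC[C@H](C)C#C[Si](C(C)C)(C(C)C)C(C)C | intermediate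
16 | (S,3E,7E)-4,8,12-trimethyl-14-(triisopropylsilyl)tetradeca-3,7-dien-13-yn-1-ol | OCC/C=C(\C)CC/C=C(\C)CCC[C@H](C)C#C[Si](C(C)C)(C(C)C)C(C)C | intermediate
17 | (S,7E,11E)-(14-iodo-3,7,11-trimethyltetradeca-7,11-dien-1-yn-1-yl)triisopropylsilane | ICC/C=C(\C)CC/C=C(\C)CCC[C@H](C)C#C[Si](C(C)C)(C(C)C)C(C)C | intermediate
18 | 3-bromofuran | Brc1ccoc1 | starting material
19 | [(S,3E,7E)-4,8,12-trimethyl-14-(triisopropylsilyl)tetradeca-3,7-dien-13-yn-1-yl]zinc iodide | I[Zn]CC/C=C(\C)CC/C=C(\C)CCC[C@H](C)C#C[Si](C(C)C)(C(C)C)C(C)C | intermediate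
20 | (S,7E,11E)-[14-(furan-3-yl)-3,7,11-trimethyltetradeca-7,11-dien-1-yn-1-yl]triisopropylsilane | o1ccc(c1)CC/C=C(\C)CC/C=C(\C)CCC[C@H](C)C#C[Si](C(C)C)(C(C)C)C(C)C | intermediate
21 | 3-[(S,3E,7E)-4,8,12-trimethyltetradeca-3,7-dien-13-yn-1-yl]furan | o1ccc(c1)CC/C=C(\C)CC/C=C(\C)CCC[C@H](C)C#C | intermediate
22 | methyl propiolate | C#CC(=O)OC | starting material
23 | methyl (Z)-2-(hydroxymethyl)-3-iodoacrylate (iodine cis to the ester) | COC(=O)/C(CO)=C\I | intermediate
24 | (Z)-2-(hydroxymethyl)-3-iodoacrylic acid | OC(=O)/C(CO)=C\I | intermediate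
25 | (2Z,6S,10E,14E)-17-(furan-3-yl)-2-(hydroxymethyl)-6,10,14-trimethylheptadeca-2,10,14-trien-4-ynoic acid | o1ccc(c1)CC/C=C(\C)CC/C=C(\C)CCC[C@H](C)C#C/C=C(/CO)C(=O)O | intermediate
26 | (5Z)-5-[(2S,6E,10E)-13-(furan-3-yl)-2,6,10-trimethyltrideca-6,10-dien-1-ylidene]-3-(hydroxymethyl)furan-2(5H)-one | C/C(=C\CCc1ccoc1)CC/C=C(\C)CCC[C@H](C)/C=C1/C=C(CO)C(=O)O1 | target

Total step count: 14. Longest linear sequence: 11 steps (steps 1–4, 6–11 and 14); step 5 prepares the reagent solution 7, and steps 12 and 13 prepare the iodo acid 24.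

Steps most likely to fail

Step 8 (key step). The risk is inefficient formation or thermal decay of the mixed cuprate, so that the valuable alkyl ligand is lost by protonation or homocoupling before it migrates, and sluggish C-methylation of the alkenylcopper. The fallback sets out from iodide 12 and makes the same carbon–carbon bond by plain SN2 alkylation: a portion of 5-lithio-2,3-dihydrofuran 7 is alkylated with 12 (THF/DMPU, −30 → 20 °C) to give (S,E)-[10-(4,5-dihydrofuran-2-yl)-3,7-dimethyldec-7-en-1-yn-1-yl]triisopropylsilane F1. A nickel-catalysed Kumada-type ring-opening cross-coupling of this cyclic enol ether with MeMgBr (NiCl2(PPh3)2 cat., toluene, 80 °C) then replaces the ring C–O bond by C–CH3 with retention and comes back to the route at alcohol 16.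

Step 6. The risk is 5-exo-dig carbolithiation of the silylalkyne by alkyllithium 8 during exchange or transmetalation, together with the same loss of the alkyl ligand from copper as in step 8. The fallback sets out from iodide 5 and never places a carbanion five atoms from the silylalkyne: SN2 displacement with lithium acetylide–ethylenediamine complex (DMSO, 20 °C) gives (S)-(3-methylocta-1,7-diyn-1-yl)triisopropylsilane F2. Zirconium-catalysed methylalumination of the terminal alkyne (Me3Al, Cp2ZrCl2, CH2Cl2, 20 °C; syn addition with methyl on the internal carbon), conversion of the alkenylalane to the alanate with n-BuLi and opening of oxirane with retention at the alkenyl carbon then comes back to the route at alcohol 11.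

Step 12. The risk is poor interception of the magnesium iodoallenolate by monomeric formaldehyde (oligomerisation of the aldehyde, protonation to the simple iodoacrylate) and loss of Z selectivity with so small an electrophile. The fallback sets out from methyl propiolate 22 and avoids the iodoallenolate altogether: anti addition of Br2 gives methyl (E)-2,3-dibromoacrylate F3, and regioselective Sonogashira coupling of its C3–Br bond with alkyne 21 (Pd(PPh3)4, CuI, Et3N, THF) gives methyl (2E,6S,10E,14E)-2-bromo-17-(furan-3-yl)-6,10,14-trimethylheptadeca-2,10,14-trien-4-ynoate F4. Stille coupling with Bu3SnCH2OH (Pd(PPh3)4, dioxane, 80 °C) installs the hydroxymethyl group with retention to give methyl (2Z,6S,10E,14E)-17-(furan-3-yl)-2-(hydroxymethyl)-6,10,14-trimethylheptadeca-2,10,14-trien-4-ynoate F5. Saponification (LiOH, THF/H2O) comes back to the route at acid 25, which is then closed to 26 with AgNO3 (monovalent silver, acetone, rt) in the 5-exo-dig mode with anti addition.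

Further compounds
F1 | step 8 | (S,E)-[10-(4,5-dihydrofuran-2-yl)-3,7-dimethyldec-7-en-1-yn-1-yl]triisopropylsilane | O1CCC=C1CC/C=C(\C)CCC[C@H](C)C#C[Si](C(C)C)(C(C)C)C(C)C
F2 | step 6 | (S)-(3-methylocta-1,7-diyn-1-yl)triisopropylsilane | C#CCCC[C@H](C)C#C[Si](C(C)C)(C(C)C)C(C)C
F3 | step 12 | methyl (E)-2,3-dibromoacrylate | COC(=O)/C(Br)=C\Br
F4 | step 12 | methyl (2E,6S,10E,14E)-2-bromo-17-(furan-3-yl)-6,10,14-trimethylheptadeca-2,10,14-trien-4-ynoate | o1ccc(c1)CC/C=C(\C)CC/C=C(\C)CCC[C@H](C)C#C/C=C(/Br)C(=O)OC
F5 | step 12 | methyl (2Z,6S,10E,14E)-17-(furan-3-yl)-2-(hydroxymethyl)-6,10,14-trimethylheptadeca-2,10,14-trien-4-ynoate | o1ccc(c1)CC/C=C(\C)CC/C=C(\C)CCC[C@H](C)C#C/C=C(/CO)C(=O)OC
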